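**Retrosynthetic overview**

1. GA65 ⇐ its 7,20-acylal lactone (C20 at the aldehyde level, C6 epimeric) carrying the 16-en-15-one; the endgame is 15-ketone reduction, methanolysis with C6 epimerisation, and saponification.
2. Ring D ⇐ radical 1,2-acyl shift of C16 from C12 to C13 in an ent-atisane-type bicyclo[2.2.2]octane-13,16-dione. Rings B and C ⇐ one intramolecular Diels–Alder reaction on a dearomatised arene that forms C8–C9 and C11–C12.
3. Enabling feature: C8, C14, C13, C12, C16 and C15 (all atoms of rings C and D outside ring B) form one six-membered carbocycle once C16 sits on C12. With oxygen on C15, C16 and C13 this ring is a 3-alkyl-2,5-dimethoxyphenol, and C9=C11 is a vinyl group on C10, three atoms (C6, C5, C10) from diene terminus C8.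
4. Ring A ⇐ methyl 3-oxocyclohex-1-ene-1-carboxylate: one catalytic conjugate addition sets C10, a C20–O-tethered Michael addition/methylation relays C5 and C4, and the arene is joined at C6 by enolate arylation.
5. Order of ring formation: ring A (purchased) → temporary δ-lactone (C6–C7–O–C20) → rings B and C together (key step) → ring D (acyl shift) → lactone opened.

Key step: step 10

Remark: GA65 denotes the target gibberellin; gibberellane numbering (C1–C20) is used for all intermediates; both starting materials are taken as catalogue compounds; the acetal carbon C20 is a mixture of both configurations from step 2 until it becomes the aldehyde carbon in step 17 and is written without a stereodescriptor.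

**Route**

Step 1
Reactants: 1 methyl 3-oxocyclohex-1-ene-1-carboxylate
Product: 3 methyl (1R)-1-ethenyl-3-(trifluoromethylsulfonyloxy)cyclohex-2-ene-1-carboxylate, via bromomagnesium enolate 2 (not isolated)
Conditions: CH2=CHMgBr, Cu(OTf)2 (5 mol %), chiral N-heterocyclic carbene ligand (6 mol %, from its imidazolinium salt), Et2O, −30 °C; then PhNTf2, THF, −30 °C to rt
Reagents that add atoms: vinylmagnesium bromide C=C[Mg]Br; N-phenylbis(trifluoromethanesulfonimide) O=S(=O)(N(c1ccccc1)S(=O)(=O)C(F)(F)F)C(F)(F)F
Why: Copper-catalysed asymmetric conjugate addition of the vinyl Grignard reagent to the ester-bearing β-carbon of the doubly activated enone should create the C10 quaternary centre, the ligand enantiomer being chosen to give the (R)-configuration, and the regiodefined magnesium enolate is trapped on oxygen as the enol triflate.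

Step 2
Reactants: 3 methyl (1R)-1-ethenyl-3-(trifluoromethylsulfonyloxy)cyclohex-2-ene-1-carboxylate
Product: 5 [(1R)-1-ethenyl-3-(trifluoromethylsulfonyloxy)cyclohex-2-en-1-yl](methoxy)methyl acetate, via aluminium hemiacetal 4 (not isolated)
Conditions: i-Bu2AlH, CH2Cl2, −78 °C; then pyridine, DMAP, Ac2O, −78 to 0 °C
Reagents that add atoms: acetic anhydride CC(=O)OC(C)=O
Why: Hydride addition to the only ester stops at the aluminium hemiacetal at −78 °C and this is acetylated in the flask (reductive acetylation of an ester to an α-acetoxy ether), so C20 reaches the aldehyde oxidation level and carries the acetate that later serves as tethered nucleophile; the enol triflate is inert and the new acetal centre is of no consequence.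

Step 3
Reactants: 5 [(1R)-1-ethenyl-3-(trifluoromethylsulfonyloxy)cyclohex-2-en-1-yl](methoxy)methyl acetate
Product: 6 methyl (3R)-3-[acetoxy(methoxy)methyl]-3-ethenylcyclohex-1-ene-1-carboxylate
Conditions: Pd(OAc)2 (5 mol %), 1,3-bis(diphenylphosphino)propane, CO (1 atm), MeOH (10 equiv), i-Pr2NEt, DMF, 50 °C
Reagents that add atoms: carbon monoxide [C-]#[O+]; methanol CO
Why: Palladium-catalysed methoxycarbonylation of the alkenyl triflate (oxidative addition, CO insertion, methanolysis of the acylpalladium) installs C19 as the α,β-unsaturated ester that is the Michael acceptor, under weakly basic conditions that should leave the acetoxy acetal intact.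

Step 4
Reactants: 6 methyl (3R)-3-[acetoxy(methoxy)methyl]-3-ethenylcyclohex-1-ene-1-carboxylate
Product: 8 ring A acylal lactone (4α-CO2Me/4β-Me/5β-H/10β-vinyl), via lithium ester enolate 7 (not isolated)
Conditions: LiN(i-Pr)2, THF, −78 to −40 °C; then MeI, DMPU, −78 to −20 °C
Reagents that add atoms: iodomethane CI
Why: Proposed new method: kinetic deprotonation of the acetate gives an ester enolate held on the α-face by the C20–O tether, so that intramolecular 6-exo Michael addition to C5 must place C6 cis to C20 (5β-H) and close the δ-lactone, and the C4 ester enolate so formed is methylated in the same flask anti to the new C5–C6 bond and to the axial C20 bridge (4β-Me, 4α-CO2Me); the closest known reaction types are Michael-initiated ring closure (tandem Michael addition–enolate alkylation) of ester enolates and the Michael additions of lithium enolates of acetal esters such as 1,3-dioxolan-4-ones, which are stable at −78 °C.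

Step 5
Reactants: 9 3-bromo-2-hydroxy-5-methoxybenzaldehyde
Product: 10 3-bromo-2,5-dimethoxybenzaldehyde
Conditions: MeI, K2CO3, DMF, rt
Reagents that add atoms: iodomethane CI
Why: Williamson O-methylation of the phenoxide fixes the methoxy group that becomes one arm of the C15 ketal.

Step 6
Reactants: 10 3-bromo-2,5-dimethoxybenzaldehyde
Product: 12 3-bromo-2,5-dimethoxyphenol, via aryl formate 11 (not isolated)
Conditions: mCPBA, CH2Cl2, rt; then K2CO3 (cat.), MeOH, rt
Reagents that add atoms: 3-chloroperoxybenzoic acid OOC(=O)c1cccc(Cl)c1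
Why: Baeyer–Villiger (Dakin-type) oxidation, in which the electron-rich aryl group migrates to give the aryl formate, followed by methanolysis, places the phenol oxygen on the carbon that becomes C16.

Step 7
Reactants: 12 3-bromo-2,5-dimethoxyphenol
Product: 13 (3-bromo-2,5-dimethoxyphenoxy)(tert-butyl)dimethylsilane
Conditions: TBSCl, imidazole, DMF, rt
Reagents that add atoms: tert-butyldimethylsilyl chloride CC(C)(C)[Si](C)(C)Cl
Why: Silylation masks the phenol during the enolate arylation.

Step 8
Reactants: 8 ring A acylal lactone; 13 (3-bromo-2,5-dimethoxyphenoxy)(tert-butyl)dimethylsilane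
Product: 14 C6-aryl lactone silyl ether (6β-H)
Conditions: LiN(SiMe3)2, THF, −78 °C; ZnCl2; then 13, Pd(dba)2 (3 mol %), P(t-Bu)3 (3 mol %), THF, rt
Reagents that add atoms: none
Why: Palladium-catalysed α-arylation of the lactone as its zinc (Reformatsky-type) enolate forms the C6–aryl bond at the only enolisable position, and the epimerisable C6 centre is expected to settle with the aryl group trans to the quaternary C4 branch on the lactone ring (H-6 β), which is the epimer whose aryl group lies on the same face of the lactone ring as the C10 vinyl group.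

Step 9
Reactants: 14 C6-aryl lactone silyl ether
Product: 15 C6-aryl lactone phenol
Conditions: n-Bu4NF, AcOH, THF, 0 °C
Reagents that add atoms: none
Why: Buffered fluoride cleaves the aryl silyl ether much faster than it affects the acylal lactone or the ester (desilylation).

Step 10
Reactants: 15 C6-aryl lactone phenol
Product: 18 13,16-dioxo-15,15-dimethoxy pentacycle, via dienone 16 (not isolated), via enol-ether cycloadduct 17 (not isolated)
Conditions: PhI(OAc)2, MeOH, 0 °C; then toluene, 110 °C; then aq. oxalic acid, THF, rt
Reagents that add atoms: methanol CO; water O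
Why: Two-electron oxidation of the guaiacol-type phenol gives a phenoxonium ion that methanol traps at the methoxy-bearing ortho carbon (para to the second methoxy group) to give the 6,6-dimethoxycyclohexa-2,4-dienone 16 (a masked o-benzoquinone), whose diene C8=C14–C13=C12 adds thermally to the tethered vinyl group C9=C11 in a concerted suprafacial [4+2] cycloaddition, the closest known reaction type being the oxidative dearomatisation/intramolecular Diels–Alder reaction of masked o-benzoquinones. Ring B (C5–C6–C8–C9–C10) closes in the fused mode by bonding of diene terminus C8 to C9 through the three-atom tether C6–C5–C10, and the bicyclo[2.2.2]octene closes by bonding of C11 to the other diene terminus C12. C9 is controlled by the trans junction of rings A and B, because only the tether conformer with C11 pseudo-equatorial on the forming cyclopentane lets the vinyl group lie parallel to the C8···C12 axis; C8 is controlled by π-facial choice, the dienone being attacked on the face that puts quaternary C10 under diene carbon C14 (endo) and H-6 towards the C15 ketal, whereas the other face would press C10 and the C7 lactone carbonyl against the ketal methoxy groups; bridgehead C12 follows from the suprafacial addition. The step needs cycloaddition to win over dimerisation of the dienone and needs one π-face, which intramolecularity, the substituents at C8 and C13 and the rigid cis-fused lactone (no rotamers about C5–C6, defined C6) should secure. Mild aqueous acid in the work-up hydrolyses only the C13 enol ether, the α-keto ketal at C15 being deactivated, to give diketone 18.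

Step 11
Reactants: 18 13,16-dioxo-15,15-dimethoxy pentacycle
Product: 19 13-hydroxy-16-ketone (hydroxyl syn to the C9–C11 bridge)
Conditions: LiBH(s-Bu)3, THF, −78 °C; AcOH quench at −78 °C
Reagents that add atoms: none
Why: The bulky hydride should reduce only the C13 ketone, which is flanked by the C14 methylene group, and not the C16 ketone shielded by the quaternary ketal carbon (chemoselective ketone reduction); attack from the face syn to the C15–C16 bridge gives the carbinol drawn, but either C13 epimer serves because this centre becomes a radical in step 13, and the cold acidic quench forestalls retro-aldol cleavage of the β-alkoxide.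

Step 12
Reactants: 19 13-hydroxy-16-ketone
Product: 20 13-O-(phenoxythiocarbonyl) derivative
Conditions: PhOC(S)Cl, pyridine, DMAP, CH2Cl2, rt
Reagents that add atoms: O-phenyl chlorothionoformate S=C(Cl)Oc1ccccc1
Why: Acylation of the secondary alcohol under weakly basic conditions (no retro-aldol of the β-hydroxy ketone) gives the thionocarbonate needed for radical deoxygenation.

Step 13
Reactants: 20 13-O-(phenoxythiocarbonyl) derivative
Product: 21 15,15-dimethoxy-16-oxo ent-gibberellane lactone
Conditions: (Me3Si)3SiH (slow addition), AIBN, toluene, 90 °C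
Reagents that add atoms: none
Why: Silyl radical addition to the thiocarbonyl group and C–O scission (Barton–McCombie type) give the C13 radical, which adds 3-exo to the neighbouring C16 carbonyl and reopens with cleavage of C12–C16 (radical 1,2-acyl shift of the Dowd–Beckwith type), turning the bicyclo[2.2.2]octane into the bicyclo[3.2.1]octane of the target before the C12 radical is reduced; C13 becomes the bridgehead whose configuration the bicycle dictates, and slow addition of the hydrogen donor lets the shift precede reduction.

Step 14
Reactants: 21 15,15-dimethoxy-16-oxo ent-gibberellane lactone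
Product: 22 15,15-dimethoxy-16-methylene lactone
Conditions: Ph3PCH3Br, KOt-Bu, THF, 0 to 60 °C
Reagents that add atoms: methyltriphenylphosphonium bromide C[P+](c1ccccc1)(c1ccccc1)c1ccccc1.[Br-]
Why: Wittig methylenation of the C16 ketone, which cannot enolise towards the bridgehead or the ketal carbon, installs C17 while the esters react much more slowly with the ylide and the bridgehead C6–H of the lactone resists deprotonation.

Step 15
Reactants: 22 15,15-dimethoxy-16-methylene lactone
Product: 23 16-en-15-one lactone
Conditions: pyridinium p-toluenesulfonate, acetone/H2O, rt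
Reagents that add atoms: water O
Why: The dimethyl ketal is now allylic and ionises readily, so mild acid-catalysed ketal hydrolysis should unveil the enone without opening the acylal lactone.

Step 16
Reactants: 23 16-en-15-one lactone
Product: 24 15β-hydroxy-16-ene lactone
Conditions: NaBH4, CeCl3·7H2O, MeOH, −78 °C
Reagents that add atoms: none
Why: Luche 1,2-reduction of the exo-methylene ketone, with hydride delivered to the exo face of the bicyclo[3.2.1]octanone (the side of the one-carbon bridge C14, away from H-9 and the axial H-11), should give the endo 15β-alcohol, the hydroxyl pointing away from C14 as in the target.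

Step 17
Reactants: 24 15β-hydroxy-16-ene lactone
Product: 26 GA65 dimethyl ester, via 6-epi dimethyl ester 25 (not isolated)
Conditions: NaOMe (0.3 equiv), MeOH, 50 °C
Reagents that add atoms: methanol CO
Why: Methoxide opens the acylal lactone to the C7 methyl ester and a hemiacetal anion that collapses to the C20 aldehyde (transesterification), and the freed C7 ester, no longer held at a bridgehead, then epimerises at C6 by enolisation to the more stable 6β-ester, in which C7 is trans to the α-substituents on C4 and C10.

Step 18
Reactants: 26 GA65 dimethyl ester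
Product: 27 GA65
Conditions: LiOH, THF/H2O, 40 °C; then 1 M HCl to pH 3
Reagents that add atoms: water O
Why: Saponification cleaves the C7 ester directly and the hindered axial C19 ester with assistance from the neighbouring C20 aldehyde hydrate (intramolecular nucleophilic catalysis through a lactol), and the aldehyde cannot enolise because C10 is quaternary.

**Compound list**

1 | methyl 3-oxocyclohex-1-ene-1-carboxylate | COC(=O)C1=CC(=O)CCC1 | starting material
2 | bromomagnesium (3R)-3-ethenyl-3-(methoxycarbonyl)cyclohex-1-en-1-olate | C=C[C@]1(C(=O)OC)CCCC(O[Mg]Br)=C1 | intermediate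
3 | methyl (1R)-1-ethenyl-3-(trifluoromethylsulfonyloxy)cyclohex-2-ene-1-carboxylate | C=C[C@]1(C(=O)OC)CCCC(OS(=O)(=O)C(F)(F)F)=C1 | intermediate
4 | diisobutylaluminium hemiacetal alkoxide from 3 | C=C[C@]1(C(OC)O[Al](CC(C)C)CC(C)C)CCCC(OS(=O)(=O)C(F)(F)F)=C1 | intermediate
5 | [(1R)-1-ethenyl-3-(trifluoromethylsulfonyloxy)cyclohex-2-en-1-yl](methoxy)methyl acetate (both acetal epimers) | C=C[C@]1(C(OC)OC(C)=O)CCCC(OS(=O)(=O)C(F)(F)F)=C1 | intermediate
6 | methyl (3R)-3-[acetoxy(methoxy)methyl]-3-ethenylcyclohex-1-ene-1-carboxylate (both acetal epimers) | C=C[C@]1(C(OC)OC(C)=O)CCCC(C(=O)OC)=C1 | intermediate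
7 | lithium ester enolate (C4=C19) of the cyclised Michael adduct | C=C[C@]12CCCC(=C(OC)O[Li])[C@H]1CC(=O)OC2OC | intermediate
8 | ring A acylal lactone: methyl 8a-ethenyl-1-methoxy-5-methyl-3-oxooctahydro-1H-isochromene-5-carboxylate (4α-CO2Me, 4β-Me, 5β-H, 10β-vinyl, 10α-C20; δ-lactone C7(=O)–O–C20H(OMe)) | C=C[C@]12CCC[C@@](C)(C(=O)OC)[C@H]1CC(=O)OC2OC | intermediate
9 | 3-bromo-2-hydroxy-5-methoxybenzaldehyde | COc1cc(Br)c(O)c(C=O)c1 | starting material
10 | 3-bromo-2,5-dimethoxybenzaldehyde | COc1cc(Br)c(OC)c(C=O)c1 | intermediate
11 | 3-bromo-2,5-dimethoxyphenyl formate | COc1cc(Br)c(OC)c(OC=O)c1 | intermediate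
12 | 3-bromo-2,5-dimethoxyphenol | COc1cc(Br)c(OC)c(O)c1 | intermediate
13 | (3-bromo-2,5-dimethoxyphenoxy)(tert-butyl)dimethylsilane | COc1cc(Br)c(OC)c(O[Si](C)(C)C(C)(C)C)c1 | intermediate
14 | C6-aryl lactone silyl ether: 8 with 3-(tert-butyldimethylsilyloxy)-2,5-dimethoxyphenyl on C6 (6β-H, C7 α) | C=C[C@]12CCC[C@@](C)(C(=O)OC)[C@H]1[C@H](c1cc(OC)cc(O[Si](C)(C)C(C)(C)C)c1OC)C(=O)OC2OC | intermediate
15 | C6-aryl lactone phenol: 3-hydroxy-2,5-dimethoxyphenyl on C6 | C=C[C@]12CCC[C@@](C)(C(=O)OC)[C@H]1[C@H](c1cc(OC)cc(O)c1OC)C(=O)OC2OC | intermediate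
16 | masked o-benzoquinone: 3,6,6-trimethoxy-5-oxocyclohexa-1,3-dien-1-yl group on C6 | C=C[C@]12CCC[C@@](C)(C(=O)OC)[C@H]1[C@H](C1=CC(OC)=CC(=O)C1(OC)OC)C(=O)OC2OC | intermediate
17 | enol-ether cycloadduct: 13-methoxy-13-ene, 16-oxo, 15,15-dimethoxy; bicyclo[2.2.2]octene with C12–C16 bond; 8β-C15, 9β-H | O=C1C(OC)(OC)[C@]23C=C(OC)[C@H]1C[C@H]2[C@]45CCC[C@@](C)(C(=O)OC)[C@H]4[C@H]3C(=O)OC5OC | intermediate
18 | 13,16-dioxo-15,15-dimethoxy pentacycle (ent-atisane-type C12–C16 connectivity; 6-epi 7,20-acylal lactone) | O=C1C(OC)(OC)[C@]23CC(=O)[C@H]1C[C@H]2[C@]45CCC[C@@](C)(C(=O)OC)[C@H]4[C@H]3C(=O)OC5OC | intermediate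
19 | 13-hydroxy-16-ketone (hydroxyl syn to the C9–C11 bridge) | O=C1C(OC)(OC)[C@]23C[C@@H](O)[C@H]1C[C@H]2[C@]45CCC[C@@](C)(C(=O)OC)[C@H]4[C@H]3C(=O)OC5OC | intermediate
20 | 13-O-(phenoxythiocarbonyl) derivative of 19 | O=C1C(OC)(OC)[C@]23C[C@@H](OC(=S)Oc6ccccc6)[C@H]1C[C@H]2[C@]45CCC[C@@](C)(C(=O)OC)[C@H]4[C@H]3C(=O)OC5OC | intermediate
21 | 15,15-dimethoxy-16-oxo ent-gibberellane lactone (C16 on C13; C12 methylene; 6-epi 7,20-acylal lactone; 19-methyl ester) | O=C1[C@@H]2CC[C@H]3[C@]45CCC[C@@](C)(C(=O)OC)[C@H]4[C@@H](C(=O)OC5OC)[C@]3(C2)C1(OC)OC | intermediate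
22 | 15,15-dimethoxy-16-methylene lactone | C=C1[C@@H]2CC[C@H]3[C@]45CCC[C@@](C)(C(=O)OC)[C@H]4[C@@H](C(=O)OC5OC)[C@]3(C2)C1(OC)OC | intermediate
23 | 16-en-15-one lactone | C=C1[C@@H]2CC[C@H]3[C@]45CCC[C@@](C)(C(=O)OC)[C@H]4[C@@H](C(=O)OC5OC)[C@]3(C2)C1=O | intermediate
24 | 15β-hydroxy-16-ene lactone (hydroxyl endo, anti to C14) | C=C1[C@@H]2CC[C@H]3[C@]45CCC[C@@](C)(C(=O)OC)[C@H]4[C@@H](C(=O)OC5OC)[C@]3(C2)[C@@H]1O | intermediate
25 | 6-epi-GA65 dimethyl ester (C7 α) | C=C1[C@@H]2CC[C@H]3[C@]4(C=O)CCC[C@@](C)(C(=O)OC)[C@H]4[C@@H](C(=O)OC)[C@]3(C2)[C@@H]1O | intermediate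
26 | GA65 dimethyl ester | C=C1[C@@H]2CC[C@H]3[C@]4(C=O)CCC[C@@](C)(C(=O)OC)[C@H]4[C@H](C(=O)OC)[C@]3(C2)[C@@H]1O | intermediate
27 | GA65 (the target gibberellin: 15-hydroxy-20-oxo-16-ene 7,19-dicarboxylic acid) | C=C1[C@@H]2CC[C@H]3[C@]4(C=O)CCC[C@@](C)(C(=O)O)[C@H]4[C@H](C(=O)O)[C@]3(C2)[C@@H]1O | target

**Step count and risks**

Total step count: 18. Longest linear sequence: 15 steps (steps 1–4 and 8–18); the arene is made in 3 steps (5–7).

The three steps most likely to fail:

Step 4 (carries the label). The lithium enolate of the acetal ester may lose the hemiacetal alkoxide as a ketene, or transfer a proton to the new lactone, before the hindered ring closure and the methylation are complete. The fallback sets out from compound 6 and avoids a free lithium enolate altogether. Deprotonation with LiN(i-Pr)2 in the presence of Me3SiCl at −100 °C (internal quench) should give the ketene silyl acetal F1. A catalytic fluoride source (tris(dimethylamino)sulfonium difluorotrimethylsilicate) should then trigger the intramolecular Mukaiyama–Michael addition with silyl transfer, giving the C4 silyl ketene acetal F2. A full equivalent of the same fluoride source with MeI at −78 °C then methylates F2 on carbon from the β-face (fluoride-mediated alkylation of a silyl ketene acetal), and the route is rejoined at compound 8.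

Step 10. The electron-rich vinylogous-ester dienone may add too slowly to the unactivated vinyl group, so that dimerisation, decomposition or loss of facial control takes over. The fallback sets out from compound 8 and moves the C13 oxygen to a later stage, so that the parent, more reactive masked o-benzoquinone is used. The catalogue compound 3-bromo-2-methoxyphenol is silylated to the silyl ether F3 and coupled with the zinc enolate of 8 (as in step 8) to give the C6-aryl lactone F4. Desilylation gives the phenol F5, and PhI(OAc)2 in MeOH followed by heating should give the 13-ene cycloadduct F7 through the 6,6-dimethoxycyclohexa-2,4-dienone F6. Hydroboration with BH3·THF places boron on C13, remote from quaternary C8, and reduces the C16 ketone; oxidative work-up with NaBO3·4H2O gives the 13,16-diol F8. Dess–Martin oxidation of F8 rejoins the route at diketone 18.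

Step 13. Hydrogen transfer to the C13 radical may outrun the 1,2-acyl shift, or the radical equilibrium may not favour the bicyclo[3.2.1]octane. The fallback sets out from compound 19 and uses the faster homoallyl–homoallyl radical rearrangement (1,2-vinyl shift) through the exocyclic alkene instead of the ketone. Compound 19 is silylated (Et3SiOTf, 2,6-lutidine) to the triethylsilyl ether F9, and Wittig methylenation of the C16 ketone gives the 16-methylene silyl ether F10. Desilylation with n-Bu4NF, which leaves the now allylic ketal untouched, gives the 16-methylene 13-alcohol F11, and PhOC(S)Cl converts this into the thionocarbonate F12. With Bu3SnH and AIBN under slow addition, the C13 radical from F12 should add 3-exo to C16 of the alkene and reopen with cleavage of C12–C16. This rejoins the route at compound 22 and makes step 14 unnecessary.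

Further compounds
F1 | step 4 | ketene silyl acetal of 6 | C=C[C@]1(C(OC)OC(=C)O[Si](C)(C)C)CCCC(C(=O)OC)=C1
F2 | step 4 | C4 silyl ketene acetal of the cyclised lactone | C=C[C@]12CCCC(=C(OC)O[Si](C)(C)C)[C@H]1CC(=O)OC2OC
F3 | step 10 | (3-bromo-2-methoxyphenoxy)(tert-butyl)dimethylsilane | COc1c(Br)cccc1O[Si](C)(C)C(C)(C)C
F4 | step 10 | C6-aryl lactone without the C13 methoxy group, silyl ether | C=C[C@]12CCC[C@@](C)(C(=O)OC)[C@H]1[C@H](c1cccc(O[Si](C)(C)C(C)(C)C)c1OC)C(=O)OC2OC
F5 | step 10 | C6-aryl lactone without the C13 methoxy group, phenol | C=C[C@]12CCC[C@@](C)(C(=O)OC)[C@H]1[C@H](c1cccc(O)c1OC)C(=O)OC2OC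
F6 | step 10 | 6,6-dimethoxycyclohexa-2,4-dienone without the C13 methoxy group (not isolated) | C=C[C@]12CCC[C@@](C)(C(=O)OC)[C@H]1[C@H](C1=CC=CC(=O)C1(OC)OC)C(=O)OC2OC
F7 | step 10 | 13-ene cycloadduct (16-oxo, 15,15-dimethoxy) | O=C1C(OC)(OC)[C@]23C=C[C@H]1C[C@H]2[C@]45CCC[C@@](C)(C(=O)OC)[C@H]4[C@H]3C(=O)OC5OC
F8 | step 10 | 13,16-diol (carbinol configurations open) | OC1C(OC)(OC)[C@]23CC(O)[C@H]1C[C@H]2[C@]45CCC[C@@](C)(C(=O)OC)[C@H]4[C@H]3C(=O)OC5OC
F9 | step 13 | 13-O-triethylsilyl ether of 19 | O=C1C(OC)(OC)[C@]23C[C@@H](O[Si](CC)(CC)CC)[C@H]1C[C@H]2[C@]45CCC[C@@](C)(C(=O)OC)[C@H]4[C@H]3C(=O)OC5OC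
F10 | step 13 | 16-methylene 13-O-triethylsilyl ether | C=C1C(OC)(OC)[C@]23C[C@@H](O[Si](CC)(CC)CC)[C@H]1C[C@H]2[C@]45CCC[C@@](C)(C(=O)OC)[C@H]4[C@H]3C(=O)OC5OC
F11 | step 13 | 16-methylene 13-alcohol | C=C1C(OC)(OC)[C@]23C[C@@H](O)[C@H]1C[C@H]2[C@]45CCC[C@@](C)(C(=O)OC)[C@H]4[C@H]3C(=O)OC5OC
F12 | step 13 | 16-methylene 13-O-(phenoxythiocarbonyl) derivative | C=C1C(OC)(OC)[C@]23C[C@@H](OC(=S)Oc6ccccc6)[C@H]1C[C@H]2[C@]45CCC[C@@](C)(C(=O)OC)[C@H]4[C@H]3C(=O)OC5OC
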